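Two questions stood before me: how much target each of five flasks holds at the end, and how that row runs as the reagent charge climbs.

| flask | substrate | reagent in the second phase | remark | time | volume of the second phase over the first |
|---|---|---|---|---|---|
| beta | 16 mM | 0.80 equiv | run made earlier |  |  |
| midnight | 11 mM | 0.800 equiv |  | 15 h | 0.25 |
| dawn | 11 mM | 1.50 equiv |  | 15 h | 0.25 |
| summer | 11 mM | 3.00 equiv |  | 15 h | 0.25 |
| dusk | 11 mM | 6.00 equiv |  | 15 h | 0.25 |
| spring | 11 mM | 12.0 equiv |  | 15 h | 0.25 |

beta run (percent of the substrate charged)

| time / h | target / % | substrate / % |
|---|---|---|
| 0.833 | 4 | 91 |
| 2.50 | 15 | 82 |
| 4.00 | 21 | 75 |
| 6.00 | 28 | 67 |
| 10.0 | 38 | 56 |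

(scatter of a reading: 2 percentage points)

- amount of target at the end, in percent of the substrate charged for midnight, dawn, summer, dusk, spring, in this order
- the course of these numbers from the first flask to the last (falls, then rises / rises all the way / falls all the way / hardly changes / rises, then falls)

- for target the crystals are counted in
- in the second phase: reagent in the second phase; everything else is in the first
- charges count per volume of the first phase; a concentration in a rate is the amount of a species over the volume of its own phase; every rate counts per litre of the first phase
- as a solid, counted per litre of solution: crystals
- what was read earlier has a scatter of 2 percentage points, one standard deviation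
- reactions considered so far: reagent in the reaction phase <-> reagent in the second phase; substrate + reagent in the reaction phase -> target; reagent in the reaction phase + target -> over-reacted product; crystals <-> target
- the earlier runs hold the two phases in the same ratio of volumes as the flask asked about
- "hardly changes" means that all values lie within two and a half points (for a concentration: within two and a half percent of the largest)

I kept the books on the reagent in the last beta reading, at 10.0 h, where the charge of 0.80 equiv makes the reagent the limiting reagent. The first entry is one reagent for each substrate reacted: 44.0 % of the substrate charged. Crystals are counted in target, so they need no entry of their own. Target and substrate together leave 6.00 % of the substrate unaccounted for, and I booked that as over-reacted product, which costs one further reagent each. That makes the reagent spent equal to 50.0 % of the substrate charged, with 0.300 equiv still standing in the two phases.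

The second entry is small, so I treated it as a correction to the first. I named the leak the over-reacted product divided by the substrate reacted, both as fractions of the substrate charged. Beta reads 0.136, a rough reading, since each reading carries a scatter of 2 percentage points.

Midnight has beta's equivalents and phase ratio. Its concentration times time stands at 1.03 of beta's at that reading, so I carried over beta's reacted substrate and leak and committed to about 38.0 % of target for midnight. I expected the leak to grow with the charge, and so a rise and then a fall.

The forecast gave 39 %, 54 %, 58 %, 34 % and 12 %, with the course rises, then falls, adding: “I therefore shade the last values upward.”

The flasks gave 39.7 %, 53.1 %, 48.4 %, 24.0 % and 3.62 %, and the course rises, then falls.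

    reagent in the reaction phase ⇌ reagent in the second phase, rate k1*([reagent in the reaction phase] - [reagent in the second phase]/K1) per volume of the first phase (partition coefficient = 24.0, kL = 1.80 h⁻¹)
    substrate + reagent in the reaction phase → target (k = 84.0 M⁻¹ h⁻¹)
    reagent in the reaction phase + target → over-reacted product (k = 150 M⁻¹ h⁻¹)
    crystals ⇌ target, rate k4*(cs4 - [target]) while solid is left; crystals form when [target] > cs4 (solubility = 0.330 mM, k = 0.610 h⁻¹)

With midnight's 47.6 % of substrate reacted, beta's leak gives 6.49 % of over-reacted product against the 7.97 % that stood there. Dawn, with its larger charge and 73.6 % reacted, gets 10.0 % from beta's leak against 20.5 %, so dawn's own leak reads 0.279. Spring's leak reads 0.964, no small correction, and the step from reagent in the reaction phase and target to over-reacted product is the main reason for its low end. Spring holds 3.62 % of target with that step and 100 % without it.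

The data come from a simulation for substances that don't exist, noise included.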